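**Retrosynthetic overview**
1. Cut the central sp–sp bond of the 1,3-diyne: Cadiot–Chodkiewicz coupling of 15-bromopentadec-14-yn-1-ol with 2-(hex-5-yn-1-yl)furan. The halogen sits on the alcohol half so the furan never meets NBS.
2. Bromoalkynol ⇐ pentadec-14-yn-1-ol ⇐ (alkyne zipper) pentadec-2-yn-1-ol ⇐ tetradec-1-yne + formaldehyde.
3. Furyl alkyne ⇐ 2-(4-bromobutyl)furan + acetylide ⇐ 2-lithiofuran + 1,4-dibromobutane.
4. No ring is formed; the furan ring is bought as furan.

Assumption: the target has no stereocentre and no stereogenic double bond, so it is achiral and needs no stereocontrol. Reagents that deliver atoms (paraformaldehyde, NBS, lithium acetylide complex) are numbered like starting materials.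

**Route**

Step 1
Reactants: 1 tetradec-1-yne; 2 paraformaldehyde
Product: 5 pentadec-2-yn-1-ol, via lithium tetradec-1-yn-1-ide 3 (not isolated), via lithium pentadec-2-yn-1-olate 4 (not isolated)
Conditions: n-BuLi (1.05 equiv), THF, −78 °C; (CH2O)n (2.5 equiv), −78 °C → rt; then H2O
Reagents that add atoms: paraformaldehyde 2 (as formaldehyde), C=O
Why: Acetylide hydroxymethylation, in which n-BuLi cleanly deprotonates the terminal alkyne and the alkynyllithium adds to formaldehyde released from paraformaldehyde, with no stereocentre formed.

Step 2
Reactants: 5 pentadec-2-yn-1-ol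
Product: 7 pentadec-14-yn-1-ol, via dipotassium pentadec-14-yn-15-id-1-olate 6 (not isolated)
Conditions: KH (4 equiv), H2N(CH2)3NH2, rt, 1 h; then 5, 0 °C → rt, 3 h; then H2O
Reagents that add atoms: none
Why: Alkyne zipper reaction (KAPA isomerisation), in which repeated propargyl–allenyl proton shifts walk the triple bond along the unbranched chain away from the alkoxide until irreversible formation of the terminal acetylide 6 traps it at the chain end, with no stereocentre involved.

Step 3
Reactants: 7 pentadec-14-yn-1-ol; 8 N-bromosuccinimide
Product: 10 15-bromopentadec-14-yn-1-ol, via silver(I) 15-hydroxypentadec-1-yn-1-ide 9 (not isolated)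
Conditions: NBS (1.1 equiv), AgNO3 (10 mol%), acetone, rt, dark
Reagents that add atoms: N-bromosuccinimide 8, O=C1CCC(=O)N1Br
Why: Silver-catalysed electrophilic bromination of a terminal alkyne through its silver acetylide is selective for the C(sp)–H bond, leaves the primary alcohol untouched, and is run on this half so the furan never sees NBS.

Step 4
Reactants: 11 furan; 12 1,4-dibromobutane
Product: 14 2-(4-bromobutyl)furan, via furan-2-yllithium 13 (not isolated)
Conditions: furan (1.2 equiv), n-BuLi (1.0 equiv), THF, −78 → 0 °C; then cannulate into 12 (4 equiv), THF, −78 °C → rt; then H2O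
Reagents that add atoms: 1,4-dibromobutane 12, BrCCCCBr
Why: α-Lithiation of furan followed by SN2 alkylation, where inverse addition to a fourfold excess of the dibromide holds the reaction at mono-substitution and keeps the second primary bromide for step 5.

Step 5
Reactants: 14 2-(4-bromobutyl)furan; 15 lithium acetylide–ethylenediamine complex
Product: 16 2-(hex-5-yn-1-yl)furan
Conditions: LiC≡CH·H2NCH2CH2NH2 (1.5 equiv), DMSO, 10 °C → rt; then H2O
Reagents that add atoms: lithium acetylide–ethylenediamine complex 15, [Li+].[C-]#C.NCCN
Why: SN2 alkylation of lithium acetylide by a primary bromide in DMSO, where the acetylide is a strong nucleophile, elimination is minor and the furan is inert.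

Step 6
Reactants: 16 2-(hex-5-yn-1-yl)furan; 10 15-bromopentadec-14-yn-1-ol
Product: 18 21-(furan-2-yl)henicosa-14,16-diyn-1-ol, via copper(I) 6-(furan-2-yl)hex-1-yn-1-ide 17 (not isolated)
Conditions: CuCl (10 mol%), NH2OH·HCl (cat.), 30% aq. n-BuNH2, MeOH/THF, 0 °C → rt, N2; 16 (1.3 equiv), slow addition of 10
Reagents that add atoms: 15-bromopentadec-14-yn-1-ol 10, OCCCCCCCCCCCCCC#CBr
Why: Cadiot–Chodkiewicz cross-coupling, in which the copper(I) acetylide of 16 couples with the 1-bromoalkyne to form the sp–sp bond while hydroxylamine keeps copper as Cu(I) against Glaser homocoupling and the free OH and furan tolerate the mild aqueous amine, with no stereocentre present.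

**Compound list**
1 | tetradec-1-yne | C#CCCCCCCCCCCCC | starting material
2 | paraformaldehyde (formaldehyde unit) | C=O | starting material
3 | lithium tetradec-1-yn-1-ide | [Li+].[C-]#CCCCCCCCCCCCC | intermediate
4 | lithium pentadec-2-yn-1-olate | [Li+].[O-]CC#CCCCCCCCCCCCC | intermediate
5 | pentadec-2-yn-1-ol | OCC#CCCCCCCCCCCCC | intermediate
6 | dipotassium pentadec-14-yn-15-id-1-olate | [K+].[K+].[O-]CCCCCCCCCCCCCC#[C-] | intermediate
7 | pentadec-14-yn-1-ol | OCCCCCCCCCCCCCC#C | intermediate
8 | N-bromosuccinimide | O=C1CCC(=O)N1Br | starting material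
9 | silver(I) 15-hydroxypentadec-1-yn-1-ide | OCCCCCCCCCCCCCC#C[Ag] | intermediate
10 | 15-bromopentadec-14-yn-1-ol | OCCCCCCCCCCCCCC#CBr | intermediate
11 | furan | c1ccoc1 | starting material
12 | 1,4-dibromobutane | BrCCCCBr | starting material
13 | furan-2-yllithium | [Li]c1ccco1 | intermediate
14 | 2-(4-bromobutyl)furan | BrCCCCc1ccco1 | intermediate
15 | lithium acetylide–ethylenediamine complex | [Li+].[C-]#C.NCCN | starting material
16 | 2-(hex-5-yn-1-yl)furan | C#CCCCCc1ccco1 | intermediate
17 | copper(I) 6-(furan-2-yl)hex-1-yn-1-ide | [Cu]C#CCCCCc1ccco1 | intermediate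
18 | 21-(furan-2-yl)henicosa-14,16-diyn-1-ol | OCCCCCCCCCCCCCC#CC#CCCCCc1ccco1 | target

**Totals**
Total step count: 6. Longest linear sequence: 4 (steps 1, 2, 3, 6).

**Steps most likely to fail, with fallbacks**

Step 2 (alkyne zipper; needs rigorously dry KAPA and can stall at internal alkynes). The fallback sets out from 15, the acetylide reagent of step 5, and comes back to the route at 7. 13-Bromotridecan-1-ol F1 (bought in) is treated with 15 (3 equiv) in DMSO at 0 °C → rt. SN2 displacement of the primary bromide gives 7 directly, with no triple-bond migration. F1 is a low-volume specialty item of uncertain supply, which is why the main route does not rest on it. Compounds 1, 2 and 5 are then not needed.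

Step 6 (Cadiot–Chodkiewicz between two unactivated alkyl alkynes; homocoupling or reduction of the bromoalkyne can dominate). The fallback sets out from 7, skipping step 3 and compound 10, and comes back at 18. Compound 7 and an excess of 16 (4 equiv) are joined by oxidative Glaser–Hay-type hetero-coupling of the two terminal alkynes (NiCl2·6H2O/CuI cat., TMEDA, air, THF, rt). No haloalkyne is involved. The three possible diynes carry zero, one and two hydroxyl groups, so the mono-alcohol 18 separates easily on silica. No new isolated compound is made.

Step 4 (mono-alkylation of 2-furyllithium with a dihalide; bis-alkylation and elimination lower the yield). The fallback sets out from 11 and comes back at 16, skipping 14 and step 5. 6-Iodohex-1-yne F2 (bought in) is C-silylated (LiHMDS, THF, −78 °C; then TMSCl) to (6-iodohex-1-yn-1-yl)trimethylsilane F3. Compound 13, generated from 11 as in step 4, is alkylated with this monofunctional iodide (THF, −78 °C → rt) to give [6-(furan-2-yl)hex-1-yn-1-yl]trimethylsilane F4. K2CO3 in MeOH at rt removes the silyl group and delivers 16.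

**Further compounds**
F1 | step 2 | 13-bromotridecan-1-ol (bought in) | OCCCCCCCCCCCCCBr
F0 | step 6 | none | none
F2 | step 4 | 6-iodohex-1-yne (bought in) | C#CCCCCI
F3 | step 4 | (6-iodohex-1-yn-1-yl)trimethylsilane | C[Si](C)(C)C#CCCCCI
F4 | step 4 | [6-(furan-2-yl)hex-1-yn-1-yl]trimethylsilane | C[Si](C)(C)C#CCCCCc1ccco1
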